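From 15 °C in larch to 26 °C in cedar, with the substrate charge changed as well, the fraction of lost substrate that ends as isomer of the product reads 21.0% in larch at 90.0 min and 21.7% in cedar at 120 min, and this isomer share, a selectivity, is what I carry from flask to flask.

| flask | substrate | partner | temperature | remark | time |
|---|---|---|---|---|---|
| larch | 20 mM | 20 mM | 15 °C | run made earlier |  |
| cedar | 10 mM | 20 mM | 26 °C | run made earlier |  |
| maple | 40 mM | 20 mM | 15 °C | run made earlier |  |
| Tuesday's | 20 mM (fed, over 2.0 h) | 20.0 mM | 20 °C | all else is in the flask from the start; the feed brings no volume worth counting | 2.5 h |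
| Friday's | 20 mM (fed, over 12 min) | 20.0 mM | 20 °C | all else is in the flask from the start; the feed brings no volume worth counting | 2.5 h |
| Monday's | 20 mM | 20.0 mM |  | everything together at the start at −10 °C, warmed to 20 °C at 2.0 h | 2.5 h |
| Saturday's | 20 mM | 20.0 mM (fed, over 2.0 h) | 20 °C | all else is in the flask from the start; the feed brings no volume worth counting | 2.5 h |
| Wednesday's | 20 mM (fed, over 2.0 h) | 20.0 mM |  | the addition at −10 °C, then warmed to 20 °C; the feed brings no volume worth counting | 2.5 h |

| run | time / min | isomer of the product / % | target / % | substrate / % |
|---|---|---|---|---|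
| larch | 8.00 | 0.7 | 2.4 | 95.5 |
| larch | 15.0 | 3.1 | 4.1 | 94.0 |
| larch | 40.0 | 2.3 | 11.9 | 83.4 |
| larch | 90.0 | 6.4 | 21.1 | 69.5 |
| cedar | 15.0 | 3.6 | 12.5 | 80.9 |
| cedar | 40.0 | 8.1 | 26.8 | 60.4 |
| cedar | 80.0 | 12.8 | 42.5 | 44.3 |
| cedar | 120 | 15.4 | 49.2 | 28.9 |
| maple | 15.0 | 0.6 | 6.1 | 94.2 |
| maple | 40.0 | 2.1 | 12.1 | 84.8 |
| maple | 80.0 | 4.8 | 15.3 | 76.7 |
| maple | 120 | 7.9 | 19.8 | 69.2 |

(each reading ± 1 percentage point)



* the flask that comes out highest in amount of isomer of the product, in percent of the substrate charged; "all alike" if 1.5 percentage points covers them all (Tuesday's / Friday's / Monday's / Saturday's / Wednesday's / all alike)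
* amount of isomer of the product at the end, in percent of the substrate charged, Tuesday's
* amount of isomer of the product at the end, in percent of the substrate charged, Friday's
* amount of isomer of the product at the end, in percent of the substrate charged, Monday's
* amount of isomer of the product at the end, in percent of the substrate charged, Saturday's
* amount of isomer of the product at the end, in percent of the substrate charged, Wednesday's

My colleague holds that the isomer forms from substrate with no partner in the step, and points to maple, whose isomer-to-target ratio reads 0.174 at 40.0 min and 0.399 at 120 min, so that a flask starved of partner should pile up isomer; I answer that 2.1% carries a scatter of 1 percentage point, and I hold that isomer takes its constant share of a turnover that needs both, which with equal charges gives feeding partner and feeding substrate the same reckoning. While partner stays near its full charge my law is pseudo-first-order in substrate, the two views are then one law, and there my colleague is right.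

Let pace be the second-order constant times 20.0 mM, so that with equal charges the inverse of the fraction left grows by pace times time. The last reading of larch gives 0.293 h⁻¹, the last reading of cedar, by the form for unequal charges, gives 0.802 h⁻¹, and geometric interpolation gives 0.463 h⁻¹ at 20 °C. Friday's, treated as charged at mid-feed, keeps 47.4% of its substrate, so I expect 11.4% of isomer.

For Tuesday's I go in rounds. With partner whole and substrate at a mean of half its charge, the feed loses 46.3%; that is too much, so I put it back, taking the mean loss as a third of the end value, and get 27.1%. The last 30.0 min then leave 62.4%, so I expect 8.16% of isomer in Tuesday's and the same in Saturday's. Counting the warm minutes and nothing of the cold, I reckon 4.07% for each of Monday's and Wednesday's, which leaves Friday's highest in my reckoning.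

The forecast, my colleague's, names Saturday's, with 9.5% for Tuesday's, 14% for Friday's, 4.4% for Monday's, 17.5% for Saturday's and 4.1% for Wednesday's, on the ground that “Isomer grows at nearly the same rate per substrate regardless of partner”.

Friday's comes out highest at 11.8%, with Saturday's at 9.04%, Tuesday's at 8.85%, Monday's at 5.11% and Wednesday's at 4.75%.

    substrate + partner → target (k = 17.0 M⁻¹ h⁻¹, Ea = 72.0 kJ mol⁻¹)
    substrate + partner → isomer of the product (k = 5.50 M⁻¹ h⁻¹, Ea = 65.0 kJ mol⁻¹)
    substrate + partner → second isomer (k = 2.10 M⁻¹ h⁻¹, Ea = 71.0 kJ mol⁻¹)
    partner → decomposed reagent (k = 0.0340 h⁻¹, Ea = 109 kJ mol⁻¹)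
    (constants at 20 °C)

Over the first 2.0 h, partner averaged 37.4% of its charge in Saturday's and 99.4% in Wednesday's. Friday's ended with 47.3% of its substrate left, and the isomer share turns that loss into 11.4%. Wednesday's, read later at 6.0 h, has 35.7% of its substrate left, for which the share gives 14.0%, and the flask holds 14.5% of isomer of the product.

Readings and results are calculated from invented constants; noise was put on by code.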